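**Retrosynthetic overview**
The target is (2S)-2,3-dihydro-3',3'''-biapigenin: a (2S)-naringenin unit and an apigenin unit joined C3'–C3''' through a 2,2'-biphenol. All six OH groups are carried as benzyl ethers and freed last.
The last C–C disconnection is C2–C1' of the flavanone. It leads to 5,7-bis(benzyloxy)chromone (ring C one oxidation level up, C2 not functionalized) and an arylboronic acid that already holds the whole flavone; the union is a catalytic enantioselective 1,4-addition.
Enabling feature: in ring C, C2 is the H-bearing β-carbon of the vinylogous ester O1–C2=C3–C4=O. The matching carbon of the flavone pyranone ring is aryl-substituted and inert, and C1' lies para to O4', where a halide placeholder for boron is easy to carry.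
The boronic acid comes from Miyaura borylation of an aryl chloride, which comes from Suzuki–Miyaura formation of the C3'–C3''' biaryl bond on a 3'-bromoflavone, which comes from a 2'-hydroxychalcone.
Ring order: both A rings are bought in phloroacetophenone. Then follow chromone ring C (step 2), the flavone pyranone ring (step 4), the biaryl bond (step 5) and saturation of ring C to the flavanone (step 8).

Key step: step 8

Remark on the chemistry: the biphenyl axis bears only two ortho substituents and is taken to rotate freely, so C2 is the only stereogenic element; the (S)-diphosphine is taken to induce on chromones the same sense as on cyclic enones (2S), and its antipode would be used if the sense proved opposite.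

Step 1
Reactants: 1 2',4',6'-trihydroxyacetophenone
Product: 2 1-[2,4-bis(benzyloxy)-6-hydroxyphenyl]ethan-1-one
Conditions: BnBr (2.1 equiv), K2CO3 (2.2 equiv), DMF, 25 to 60 °C
Reagents that add atoms: benzyl bromide, BrCc1ccccc1
Why: Williamson ether synthesis in which the 4-OH and one of the two equivalent ortho OH groups are alkylated, while the remaining ortho OH is held in a strong hydrogen bond to the acetyl carbonyl and resists a weak base and two equivalents of halide.

Step 2
Reactants: 2 1-[2,4-bis(benzyloxy)-6-hydroxyphenyl]ethan-1-one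
Product: 4 5,7-bis(benzyloxy)-4H-chromen-4-one, via enaminone 3 (not isolated)
Conditions: Me2NCH(OMe)2 (2 equiv), toluene, 95 °C; concentrate; then conc. HCl (2 equiv), CH2Cl2, 25 to 40 °C
Reagents that add atoms: N,N-dimethylformamide dimethyl acetal, COC(OC)N(C)C
Why: Enaminone route to chromones, in which the acetyl CH3 condenses with the amide acetal and, on acidification, the phenol oxygen adds to the β-carbon (6-endo-trig addition–elimination) with loss of dimethylamine to close ring C at the chromone level.

Step 3
Reactants: 2 1-[2,4-bis(benzyloxy)-6-hydroxyphenyl]ethan-1-one; 5 4-(benzyloxy)-3-bromobenzaldehyde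
Product: 6 (E)-1-[2,4-bis(benzyloxy)-6-hydroxyphenyl]-3-[4-(benzyloxy)-3-bromophenyl]prop-2-en-1-one
Conditions: KOH (aq 50%), EtOH–THF, 25 °C
Reagents that add atoms: none
Why: Claisen–Schmidt condensation (crossed aldol, E1cB dehydration) between the only enolisable ketone and a non-enolisable aldehyde, which should give the thermodynamically favoured E-enone while benzyl ethers and the aryl bromide stay inert to alcoholic KOH.

Step 4
Reactants: 6 (E)-1-[2,4-bis(benzyloxy)-6-hydroxyphenyl]-3-[4-(benzyloxy)-3-bromophenyl]prop-2-en-1-one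
Product: 7 5,7-bis(benzyloxy)-2-[4-(benzyloxy)-3-bromophenyl]-4H-chromen-4-one
Conditions: I2 (10 mol%), DMSO, 125 °C
Reagents that add atoms: none
Why: Iodine-catalysed oxidative cyclisation of a 2'-hydroxychalcone in DMSO (oxa-Michael closure, α-iodination, loss of HI, reoxidation of HI by DMSO), the standard entry to 5,7-dialkoxyflavones.

Step 5
Reactants: 7 5,7-bis(benzyloxy)-2-[4-(benzyloxy)-3-bromophenyl]-4H-chromen-4-one; 8 [2-(benzyloxy)-5-chlorophenyl]boronic acid
Product: 9 5,7-bis(benzyloxy)-2-[2',6-bis(benzyloxy)-5'-chlorobiphenyl-3-yl]-4H-chromen-4-one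
Conditions: PdCl2(dppf) (5 mol%), K2CO3 (aq 2 M), 8 (1.5 equiv), 1,4-dioxane, 85 °C
Reagents that add atoms: none
Why: Suzuki–Miyaura coupling in which zerovalent palladium with a simple diphosphine inserts into the C–Br bond far faster than into the C–Cl bond of an electron-rich chloroarene, so the chloride is carried through as the placeholder for boron.

Step 6
Reactants: 9 5,7-bis(benzyloxy)-2-[2',6-bis(benzyloxy)-5'-chlorobiphenyl-3-yl]-4H-chromen-4-one
Product: 10 5,7-bis(benzyloxy)-2-[2',6-bis(benzyloxy)-5'-(4,4,5,5-tetramethyl-1,3,2-dioxaborolan-2-yl)biphenyl-3-yl]-4H-chromen-4-one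
Conditions: Pd2(dba)3 (2 mol%), XPhos (8 mol%), B2pin2 (1.5 equiv), KOAc (3 equiv), 1,4-dioxane, 100 °C
Reagents that add atoms: bis(pinacolato)diboron, CC1(C)OB(OC1(C)C)B1OC(C)(C)C(C)(C)O1
Why: Miyaura borylation of an aryl chloride, for which the bulky electron-rich biarylphosphine allows oxidative addition even para to an alkoxy group, while the flavone carbonyl and the benzyl ethers tolerate KOAc.

Step 7
Reactants: 10 5,7-bis(benzyloxy)-2-[2',6-bis(benzyloxy)-5'-(4,4,5,5-tetramethyl-1,3,2-dioxaborolan-2-yl)biphenyl-3-yl]-4H-chromen-4-one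
Product: 11 {2',6-bis(benzyloxy)-5'-[5,7-bis(benzyloxy)-4-oxo-4H-chromen-2-yl]biphenyl-3-yl}boronic acid
Conditions: NaIO4 (3 equiv), NH4OAc (3 equiv), THF–acetone–H2O, 25 °C
Reagents that add atoms: water, O
Why: Oxidative hydrolysis of a pinacol boronate, in which the ester–acid equilibrium is pulled over because periodate cleaves the released pinacol (glycol cleavage) to acetone, and nothing else in 10 is oxidised by periodate.

Step 8
Reactants: 11 {2',6-bis(benzyloxy)-5'-[5,7-bis(benzyloxy)-4-oxo-4H-chromen-2-yl]biphenyl-3-yl}boronic acid; 4 5,7-bis(benzyloxy)-4H-chromen-4-one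
Product: 12 (2S)-5,7-bis(benzyloxy)-2-{2',6-bis(benzyloxy)-5'-[5,7-bis(benzyloxy)-4-oxo-4H-chromen-2-yl]biphenyl-3-yl}-2,3-dihydro-4H-chromen-4-one
Conditions: [RhCl(C2H4)2]2 (2.5 mol%), (S)-MeO-F12-BIPHEP [(S)-6,6'-dimethoxy-2,2'-bis{bis(3,4,5-trifluorophenyl)phosphino}biphenyl, 5.5 mol%], aq KOH (10 mol%), 4 (2 equiv), CH2Cl2–H2O, 25 °C
Reagents that add atoms: none
Why: Hayashi–Miyaura reaction, the rhodium-catalysed asymmetric 1,4-addition of an arylboronic acid, which has close precedent on chromones as acceptors: the hydroxo complex of monovalent rhodium transmetalates with 11, the aryl–rhodium bond adds syn across C2=C3 of 4 with the aryl group going to the β-carbon C2, and water cleaves the oxa-π-allyl rhodium enolate to the ketone and the hydroxo complex. No ring is closed; ring C enters one oxidation level too high as a chromone and is brought to the chromanone level by the C–C bond formation itself, so the flavanone and flavone halves never have to be told apart by a redox step. The only stereocentre, C2, is set by the catalyst: the (S)-biaryl diphosphine blocks two diagonal quadrants around the metal, the flat chromone can coordinate with one face only without meeting an aryl group on phosphorus, and migration of the aryl group to that face should give 2S, the sense known for cyclic enones. The electron-poor phosphine makes the metal more electrophilic and so speeds up insertion into the electron-rich vinylogous ester at room temperature, and the almost base-free medium leaves no path for retro-oxa-Michael opening of 12. The step needs chemoselectivity between two pyranone C=C bonds, and substitution secures it: C2 of 4 bears only H, whereas the corresponding carbon of the flavone in 11 is aryl-substituted, giving a trisubstituted, conjugated alkene that does not insert under these conditions. 1,2-Addition to the new ketone is held back by the flanking 5-benzyloxy group and by CH2Cl2 as solvent, and the excess of cheap 4 should trap the aryl–rhodium species before protodeboronation wastes the valuable fragment.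

Step 9
Reactants: 12 (2S)-5,7-bis(benzyloxy)-2-{2',6-bis(benzyloxy)-5'-[5,7-bis(benzyloxy)-4-oxo-4H-chromen-2-yl]biphenyl-3-yl}-2,3-dihydro-4H-chromen-4-one
Product: 13 (2S)-2-[5'-(5,7-dihydroxy-4-oxo-4H-chromen-2-yl)-2',6-dihydroxybiphenyl-3-yl]-5,7-dihydroxy-2,3-dihydro-4H-chromen-4-one (target)
Conditions: H2 (1 atm), 10% Pd/C, THF–MeOH, 25 °C; filtration, work-up and purification without base
Reagents that add atoms: none
Why: Catalytic hydrogenolysis of aryl benzyl ethers under neutral conditions, which should be faster than reduction of the conjugated flavone C=C bond or cleavage of the cyclic benzylic C2–O1 bond, and which offers neither acid nor base for epimerisation of C2 by retro-oxa-Michael opening.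

**Compound list**
1 | 2',4',6'-trihydroxyacetophenone (phloroacetophenone) | CC(=O)c1c(O)cc(O)cc1O | starting material
2 | 1-[2,4-bis(benzyloxy)-6-hydroxyphenyl]ethan-1-one | CC(=O)c1c(O)cc(OCc2ccccc2)cc1OCc1ccccc1 | intermediate
3 | (E)-1-[2,4-bis(benzyloxy)-6-hydroxyphenyl]-3-(dimethylamino)prop-2-en-1-one (enaminone, not isolated) | CN(C)/C=C/C(=O)c1c(O)cc(OCc2ccccc2)cc1OCc1ccccc1 | intermediate
4 | 5,7-bis(benzyloxy)-4H-chromen-4-one | O=c1ccoc2cc(OCc3ccccc3)cc(OCc3ccccc3)c12 | intermediate
5 | 4-(benzyloxy)-3-bromobenzaldehyde | O=Cc1ccc(OCc2ccccc2)c(Br)c1 | starting material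
6 | (E)-1-[2,4-bis(benzyloxy)-6-hydroxyphenyl]-3-[4-(benzyloxy)-3-bromophenyl]prop-2-en-1-one | O=C(/C=C/c1ccc(OCc2ccccc2)c(Br)c1)c1c(O)cc(OCc2ccccc2)cc1OCc1ccccc1 | intermediate
7 | 5,7-bis(benzyloxy)-2-[4-(benzyloxy)-3-bromophenyl]-4H-chromen-4-one | O=c1cc(-c2ccc(OCc3ccccc3)c(Br)c2)oc2cc(OCc3ccccc3)cc(OCc3ccccc3)c12 | intermediate
8 | [2-(benzyloxy)-5-chlorophenyl]boronic acid | OB(O)c1cc(Cl)ccc1OCc1ccccc1 | starting material
9 | 5,7-bis(benzyloxy)-2-[2',6-bis(benzyloxy)-5'-chlorobiphenyl-3-yl]-4H-chromen-4-one | O=c1cc(-c2ccc(OCc3ccccc3)c(-c3cc(Cl)ccc3OCc3ccccc3)c2)oc2cc(OCc3ccccc3)cc(OCc3ccccc3)c12 | intermediate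
10 | 5,7-bis(benzyloxy)-2-[2',6-bis(benzyloxy)-5'-(4,4,5,5-tetramethyl-1,3,2-dioxaborolan-2-yl)biphenyl-3-yl]-4H-chromen-4-one | O=c1cc(-c2ccc(OCc3ccccc3)c(-c3cc(B4OC(C)(C)C(C)(C)O4)ccc3OCc3ccccc3)c2)oc2cc(OCc3ccccc3)cc(OCc3ccccc3)c12 | intermediate
11 | {2',6-bis(benzyloxy)-5'-[5,7-bis(benzyloxy)-4-oxo-4H-chromen-2-yl]biphenyl-3-yl}boronic acid | O=c1cc(-c2ccc(OCc3ccccc3)c(-c3cc(B(O)O)ccc3OCc3ccccc3)c2)oc2cc(OCc3ccccc3)cc(OCc3ccccc3)c12 | intermediate
12 | (2S)-5,7-bis(benzyloxy)-2-{2',6-bis(benzyloxy)-5'-[5,7-bis(benzyloxy)-4-oxo-4H-chromen-2-yl]biphenyl-3-yl}-2,3-dihydro-4H-chromen-4-one | O=C1C[C@@H](c2ccc(OCc3ccccc3)c(-c3cc(-c4cc(=O)c5c(OCc6ccccc6)cc(OCc6ccccc6)cc5o4)ccc3OCc3ccccc3)c2)Oc2cc(OCc3ccccc3)cc(OCc3ccccc3)c21 | intermediate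
13 | (2S)-2-[5'-(5,7-dihydroxy-4-oxo-4H-chromen-2-yl)-2',6-dihydroxybiphenyl-3-yl]-5,7-dihydroxy-2,3-dihydro-4H-chromen-4-one | O=C1C[C@@H](c2ccc(O)c(-c3cc(-c4cc(=O)c5c(O)cc(O)cc5o4)ccc3O)c2)Oc2cc(O)cc(O)c21 | target

**Step count**
Total step count: 9.
Longest linear sequence: 8 (steps 1, 3, 4, 5, 6, 7, 8, 9). Step 2 is the side branch.

**Steps most likely to fail**

Step 8.
- What may go wrong: insertion of the aryl–rhodium species into the electron-rich 5,7-dialkoxychromone may be slower than protodeboronation of the large boronic acid. Facial selectivity may also be eroded by the bulky meta-aryl substituent.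
- The fallback sets out from 11 and 4 and separates bond formation from stereocontrol.
- The C2–C1' bond is made without a chiral ligand by the conjugate addition catalysed by cationic divalent palladium (Pd(OCOCF3)2, 2,2'-bipyridine, ClCH2CH2Cl–H2O, 60 °C). This should give the racemic hexabenzyl ether F1.
- The racemate is then resolved kinetically by asymmetric transfer hydrogenation (RhCl[(R,R)-TsDPEN](C5Me5), HCO2H–NEt3, EtOAc, 25 °C, run to about half conversion).
- The 2R ketone should be reduced faster, to the cis-(2R,4R)-flavan-4-ol F2, while the 2S ketone remains. Chromatographic separation comes back to the route at 12.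

Step 9.
- What may go wrong: over-reduction of the flavone C=C bond, hydrogenolytic opening of the C2–O1 bond, or stalling because partly deprotected material is poorly soluble. Configurational integrity of the free 4'-hydroxyflavanone is lost if the medium turns basic.
- The fallback sets out from 12 and replaces reduction by Lewis-acid dealkylation with a cation scavenger (BCl3, pentamethylbenzene, CH2Cl2, −78 °C, quench with MeOH).
- The benzyl groups are transferred as cations to the arene and no hydrogen is present. It comes back to the route directly at 13 and makes no new compound.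

Step 6.
- What may go wrong: sluggish oxidative addition into the electron-rich C–Cl bond, with hydrodechlorination or decay of the catalyst taking over.
- The fallback sets out from 7 and inverts the polarity of the biaryl coupling, so that a more reactive bromide is borylated.
- Miyaura borylation of the aryl bromide 7 (PdCl2(dppf), B2pin2, KOAc, 1,4-dioxane, 90 °C) should give the flavone 3'-pinacol boronate F3.
- Commercial 4-bromo-2-iodophenol is benzylated (BnBr, K2CO3, DMF) to 1-(benzyloxy)-4-bromo-2-iodobenzene F4.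
- Suzuki–Miyaura coupling of the two at the C–I bond (Pd(PPh3)4, aq K2CO3, 1,4-dioxane, 70 °C) should give the 5'-bromo analogue of 9, F5.
- Standard Miyaura borylation of this bromide (PdCl2(dppf), B2pin2, KOAc, 1,4-dioxane, 90 °C) comes back to the route at 10.

**Further compounds**
F1 | step 8 | racemic 5,7-bis(benzyloxy)-2-{2',6-bis(benzyloxy)-5'-[5,7-bis(benzyloxy)-4-oxo-4H-chromen-2-yl]biphenyl-3-yl}-2,3-dihydro-4H-chromen-4-one | O=C1CC(c2ccc(OCc3ccccc3)c(-c3cc(-c4cc(=O)c5c(OCc6ccccc6)cc(OCc6ccccc6)cc5o4)ccc3OCc3ccccc3)c2)Oc2cc(OCc3ccccc3)cc(OCc3ccccc3)c21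
F2 | step 8 | 5,7-bis(benzyloxy)-2-{2',6-bis(benzyloxy)-5'-[(2R,4R)-5,7-bis(benzyloxy)-4-hydroxy-3,4-dihydro-2H-chromen-2-yl]biphenyl-3-yl}-4H-chromen-4-one (cis-flavan-4-ol) | O[C@@H]1C[C@H](c2ccc(OCc3ccccc3)c(-c3cc(-c4cc(=O)c5c(OCc6ccccc6)cc(OCc6ccccc6)cc5o4)ccc3OCc3ccccc3)c2)Oc2cc(OCc3ccccc3)cc(OCc3ccccc3)c21
F0 | step 9 | none | none
F3 | step 6 | 5,7-bis(benzyloxy)-2-[4-(benzyloxy)-3-(4,4,5,5-tetramethyl-1,3,2-dioxaborolan-2-yl)phenyl]-4H-chromen-4-one | O=c1cc(-c2ccc(OCc3ccccc3)c(B3OC(C)(C)C(C)(C)O3)c2)oc2cc(OCc3ccccc3)cc(OCc3ccccc3)c12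
F4 | step 6 | 1-(benzyloxy)-4-bromo-2-iodobenzene | Brc1ccc(OCc2ccccc2)c(I)c1
F5 | step 6 | 5,7-bis(benzyloxy)-2-[2',6-bis(benzyloxy)-5'-bromobiphenyl-3-yl]-4H-chromen-4-one | O=c1cc(-c2ccc(OCc3ccccc3)c(-c3cc(Br)ccc3OCc3ccccc3)c2)oc2cc(OCc3ccccc3)cc(OCc3ccccc3)c12
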